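The leftover was where I began: at 40.0 h Thursday's run still held 32.9% of its solid substrate and Tuesday's run 48.0%, so I read those runs as books to be balanced.

| flask | solid substrate | reagent | remark | time |
|---|---|---|---|---|
| Thursday's | 0.044 M | 0.10 M (in portions, 4) | run made earlier; portions every 10 h |  |
| Tuesday's | 0.056 M | 0.10 M (in portions, 4) | run made earlier; portions every 10 h |  |
| east | 0.050 M | 0.100 M (in portions, 4) | the portions of reagent follow each other after 10 h, the first at the start | 40 h |
| south-east | 0.030 M | 0.100 M | everything together at the start | 40 h |

- Thursday's (time / h: mono adduct / %, solid substrate / %): 3.00: 0.5, 85.8; 8.00: 1.6, 71.5; 15.0: 4.2, 59.7; 40.0: 25.1, 32.9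
- Tuesday's (time / h: mono adduct / %, solid substrate / %): 3.00: 0.4, 89.0; 8.00: 1.2, 77.3; 15.0: 3.6, 67.5; 40.0: 19.3, 48.0

(standard deviation of a reading: 0.3 percentage points)

- solid, in amounts per volume of the solution: solid substrate
- the analysis behind the earlier runs scatters by 0.3 percentage points, standard deviation
- at the start none of the solid substrate is in solution
- what has only dissolved of solid substrate counts as not reacted

1. which one finishes higher in amount of mono adduct, in percent of the solid substrate charged ("neither" within 2 percentage points) (east / south-east / neither)
2. amount of mono adduct at the end, in percent of the solid substrate charged, east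
3. amount of mono adduct at the end, in percent of the solid substrate charged, south-east

1. The solid substrate, charged at less than the reagent's 0.100 M, is the limiting reagent, so I kept its books in moles per litre.

2. The first entry is what left the solid. By 40.0 h Thursday's run had lost 0.0295 M and Tuesday's run 0.0291 M, from charges of 0.044 M and 0.056 M. I called their mean the draw, the concentration that has left the solid by that time under portions while solid remains: 0.0293 M, as a reading.

3. The second entry is mono adduct, a mean of 0.0109 M in those runs. The remaining 0.0184 M of the draw stood in no column.

4. For east, with the same portions, the books closed at 0.0207 M solid, 0.0109 M mono adduct and 0.0184 M unread. That put mono adduct at 21.9%.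

5. For south-east, the draw was 97.7% of the charge, which would leave 2.26% as solid at the end; but the draw was read under portions, and here the whole of the reagent stood in at the start, so I took that leftover as an upper mark. Reagent started at 0.100 M rather than 0.0250 M, so I held 36.4% as my lower mark for mono adduct.

6. The forecast chose south-east, with 21.9% for east and 50% for south-east, holding that “the charge doesn't matter” while solid remains. Its south-east figure stood higher than my mark.

7. The flasks gave south-east as the higher, with 21.9% in east and 45.1% in south-east.

    reagent + bis adduct → triple product (k = 1.52 × 10⁻⁴ L mol⁻¹ s⁻¹)
    reagent + mono adduct → bis adduct (k = 3.61 × 10⁻⁵ L mol⁻¹ s⁻¹)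
    reagent + triple product → tetra adduct (k = 4.88 × 10⁻⁶ L mol⁻¹ s⁻¹)
    solid substrate ⇌ starting material, rate k4*(cs4 - [starting material]) while solid is left; crystals form when [starting material] > cs4 (solubility = 21.0 mM, k = 3.15 × 10⁻⁵ s⁻¹)
    starting material + reagent → mono adduct (k = 9.55 × 10⁻⁵ L mol⁻¹ s⁻¹)

8. East ended with 41.4% solid, and the draw had left it 41.4%; south-east ended with 0%. A neighbouring flask, south-east with 0.12 M of solid substrate, ended with 72.1% solid, a loss of 0.0335 M, higher than the draw, with its reagent in at the start. Neither east nor south-east was at rest at 40 h. By 400 h east's mono adduct rose from 21.9% to 42.0%, with 0% solid. South-east's fell from 45.1% to 19.2%, with triple product at 65.4%.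

(The numbers in the tables are simulated with made-up constants, noise included.)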